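**Retrosynthetic overview**

1. The 1,2-dioxepine ring (C11–O–O–C15 peroxy-hemiacetal) is closed last, by ring–chain tautomerism of 11-hydroperoxy dialdehyde 34. The C11–OOH group comes from SN2 perhydrolysis (inversion) of the mesylate of (11R)-allylic alcohol 31.
2. The (12E)-alkene and the C11 centre of 31 come from ynone 26 (CBS reduction, trans-hydroalumination/iodination, Negishi coupling). 26 comes from aldehyde 22, which comes from exocyclic alkene 16 by allylic oxidation at C7 and oxidation/1,2-reduction (7β-OH).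
3. 16 comes from the ring-B allylsilane 14/15: protodesilylation turns the C8=C9/C17–Si unit into the C8=C17 methylene and the 9α-hydrogen, and a formyl group on C6 is removed by decarbonylation.
4. Key disconnection: C5–C10 and C6–C7 together, by an intramolecular Diels–Alder reaction of acyclic trienal 12 that closes rings A and B at once. Enabling feature: in ring B the allylic array C7–C8(=C17)–C9(H) is the retron of a C8=C9 cyclohexene bearing silicon on C17, that is, of a C7=C8–C9=C10 diene. C5–C6 is the dienophile (C6 is CH2 in the target, so it can carry a traceless formyl activator), and C1–C2–C3–C4 of ring A is the four-atom tether from C10 to C5.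
5. 12 comes from B-alkyl Suzuki–Miyaura union of dienamide 3 with the tetrasubstituted alkenyl iodide 9, which is made by anti-carbomagnesiation/iodination of but-2-yn-1-ol.

Key step: step 6

Assumption: the C15 hemiperoxyacetal centre equilibrates by ring–chain tautomerism, so its (R) configuration is taken as the thermodynamic outcome of the last ring closure. Labdane numbering is used for all carbocyclic compounds.

**Route**

Step 1
Reactants: 1 2,2-dimethylpent-4-enal; 2 diethyl {2-[methoxy(methyl)amino]-2-oxoethyl}phosphonate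
Product: 3 (2E)-N-methoxy-N,4,4-trimethylhepta-2,6-dienamide
Conditions: NaH, THF, 0 °C → rt
Reagents that add atoms: none
Why: Horner–Wadsworth–Emmons olefination of the neopentyl aldehyde should give the (E)-enamide under the usual thermodynamic control of a stabilised phosphonate, a masked enal that tolerates the later hydroboration and cross-coupling.

Step 2
Reactants: 4 but-2-yn-1-ol; 5 (2-bromoprop-2-en-1-yl)trimethylsilane
Product: 8 (2Z)-3-iodo-2-[3-(trimethylsilyl)prop-1-en-2-yl]but-2-en-1-ol, via alkenylmagnesium bromide 6 (not isolated), via oxamagnesacycle 7 (not isolated)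
Conditions: 5, Mg, THF, rt; then 4 (0.4 equiv), cyclohexane/THF, reflux; then I2, THF, −78 → 0 °C
Reagents that add atoms: iodine, II
Why: Alkoxide-directed anti-carbomagnesiation of a propargylic alcohol by an alkenyl Grignard reagent delivers the alkenyl group to the carbon next to CH2O and magnesium to the methyl-bearing carbon (cyclic chelate 7); iodinolysis with retention then fixes the tetrasubstituted geometry with iodine trans to the new alkenyl group.

Step 3
Reactants: 8 iodo dienol
Product: 9 4-methoxybenzyl ether of 8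
Conditions: NaH, 4-methoxybenzyl chloride, Bu4NI (cat.), THF/DMF, 0 °C
Reagents that add atoms: 4-methoxybenzyl chloride, COc1ccc(CCl)cc1
Why: Williamson etherification of the primary allylic alkoxide should proceed without touching the alkenyl iodide or the allylsilane.

Step 4
Reactants: 3 dienamide; 9 alkenyl iodide
Product: 11 (2E,8Z)-N-methoxy-9-{[(4-methoxybenzyl)oxy]methyl}-N,4,4,8-tetramethyl-10-[(trimethylsilyl)methyl]undeca-2,8,10-trienamide, via B-alkyl-9-BBN adduct 10 (not isolated)
Conditions: 9-BBN-H dimer, THF, 0 °C → rt; then 9, PdCl2(dppf) (5 mol %), AsPh3, Cs2CO3, DMF/H2O, rt → 45 °C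
Reagents that add atoms: none
Why: Anti-Markovnikov hydroboration of the monosubstituted alkene (the conjugated amide is left alone) followed by B-alkyl Suzuki–Miyaura coupling with retention of the iodide geometry should place the tether trans to the silylallyl unit, i.e. on the outside position of the future diene.

Step 5
Reactants: 11 triene Weinreb amide
Product: 12 (2E,8Z)-9-{[(4-methoxybenzyl)oxy]methyl}-4,4,8-trimethyl-10-[(trimethylsilyl)methyl]undeca-2,8,10-trienal
Conditions: i-Bu2AlH, THF, −78 °C; Rochelle salt work-up at 0 °C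
Reagents that add atoms: none
Why: Reduction of the Weinreb amide stops at the chelated tetrahedral intermediate and releases the (E)-enal only on cold work-up, so the dienophile is unmasked without heating and without an uncatalysed cycloaddition.

Step 6
Reactants: 12 trienal
Product: 14 6α-formyl-11-[(4-methoxybenzyl)oxy]-17-(trimethylsilyl)-12,13,14,15,16-pentanorlabd-8-ene (5α-H and 10β-methyl), via iminium ion 13 (not isolated)
Conditions: (2S,5S)-5-benzyl-2-tert-butyl-3-methylimidazolidin-4-one·CF3CO2H (20 mol %), MeCN/H2O 98:2, −20 → 4 °C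
Reagents that add atoms: none
Why: Reversible condensation of enal 12 with the amine salt gives the (E)-iminium ion 13, whose lowered LUMO is attacked by the tethered diene (raised in energy by four alkyl groups and the allylic C–Si bond) in a concerted, asynchronous normal-demand [4+2] cycloaddition, and hydrolysis then releases 14 and the catalyst. The closest known reaction type is the secondary-amine-catalysed enantioselective intramolecular Diels–Alder reaction of (2E,7E)-deca-2,7,9-trienals to trans-fused octalin carbaldehydes, and 2-(silylmethyl)dienes are established Diels–Alder dienes. Ring A closes through the C5–C10 bond across the C1–C4 tether (six-membered, tether exo on the dienophile), and ring B is the new cyclohexene formed in the same suprafacial event through C5–C10 and C6–C7. C5 is set by the catalyst, whose benzyl group is expected to shield the Re face of C5 (C4 > C6 > H) so that C10 adds to the Si face; C10 (β-methyl) follows from the (8Z)-geometry that puts the tether outside and the methyl inside together with the formyl-endo transition state, which gives the trans ring fusion (5α-H) and places the C6 formyl group α. The step needs trans over cis fusion and one facial sense: the first should be secured by the endo preference of the iminium dienophile and the chair-like tether with its C4 gem-dimethyl group (Thorpe–Ingold assistance), the second by the catalyst; regiochemistry is fixed by the tether, and conjugate addition of the allylsilane terminus to the iminium ion is excluded because it would need a nine-membered ring.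

Step 7
Reactants: 14 cycloadduct aldehyde
Product: 15 11-[(4-methoxybenzyl)oxy]-17-(trimethylsilyl)-12,13,14,15,16-pentanorlabd-8-ene
Conditions: RhCl(PPh3)3 (1.1 equiv), PhCN, 130 °C
Reagents that add atoms: none
Why: Tsuji–Wilkinson decarbonylation (formyl C–H oxidative addition, CO extrusion, reductive elimination) removes the activating carbon and leaves C6 as CH2 under neutral conditions that spare the allylsilane.

Step 8
Reactants: 15 ring-B allylsilane
Product: 16 11-[(4-methoxybenzyl)oxy]-12,13,14,15,16-pentanorlabd-8(17)-ene (9α-H)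
Conditions: TsOH·H2O (20 mol %), wet CH2Cl2, 0 °C → rt
Reagents that add atoms: none
Why: Protodesilylation of the allylsilane (SE2′) should protonate C9 axially from the α face, anti to the C10 methyl group, and loss of silicon from the β-silyl cation then gives the C8=C17 methylene with the C11 arm equatorial (β).

Step 9
Reactants: 16 exocyclic alkene
Product: 17 11-[(4-methoxybenzyl)oxy]-12,13,14,15,16-pentanorlabd-8(17)-en-7α-ol
Conditions: SeO2 (0.5 equiv), t-BuOOH, CH2Cl2, 0 °C → rt
Reagents that add atoms: tert-butyl hydroperoxide, CC(C)(C)OO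
Why: SeO2-mediated allylic hydroxylation (ene reaction, then [2,3]-shift) should oxidise the ring CH2 at C7 in preference to the C9 methine and deliver the axial 7α-alcohol, whose configuration is corrected in the next two steps.

Step 10
Reactants: 17 7α-alcohol
Product: 18 11-[(4-methoxybenzyl)oxy]-12,13,14,15,16-pentanorlabd-8(17)-en-7-one
Conditions: Dess–Martin periodinane, NaHCO3, CH2Cl2, 0 °C
Reagents that add atoms: none
Why: Dess–Martin oxidation under buffered conditions should give the sensitive exo-methylene ketone without isomerising the alkene into the ring.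

Step 11
Reactants: 18 enone
Product: 19 11-[(4-methoxybenzyl)oxy]-12,13,14,15,16-pentanorlabd-8(17)-en-7β-ol
Conditions: NaBH4, CeCl3·7H2O, MeOH, −78 °C
Reagents that add atoms: none
Why: Luche 1,2-reduction with axial hydride delivery from the α face (anti to the C10 methyl group) should give the equatorial 7β-alcohol.

Step 12
Reactants: 19 7β-alcohol
Product: 20 7β-[(tert-butyldimethylsilyl)oxy]-11-[(4-methoxybenzyl)oxy]-12,13,14,15,16-pentanorlabd-8(17)-ene
Conditions: TBSOTf, 2,6-lutidine, CH2Cl2, −78 → 0 °C
Reagents that add atoms: tert-butyldimethylsilyl trifluoromethanesulfonate, CC(C)(C)[Si](C)(C)OS(=O)(=O)C(F)(F)F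
Why: Silylation of the secondary allylic alcohol gives a group that survives hydride, organometallic and basic peroxide conditions and falls off in the final acid step.

Step 13
Reactants: 20 bis-ether
Product: 21 7β-[(tert-butyldimethylsilyl)oxy]-12,13,14,15,16-pentanorlabd-8(17)-en-11-ol
Conditions: DDQ, CH2Cl2/pH 7 buffer, 0 °C
Reagents that add atoms: none
Why: Oxidative cleavage of the 4-methoxybenzyl ether is orthogonal to the silyl ether and to the exocyclic alkene.

Step 14
Reactants: 21 primary alcohol
Product: 22 7β-[(tert-butyldimethylsilyl)oxy]-12,13,14,15,16-pentanorlabd-8(17)-en-11-al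
Conditions: Dess–Martin periodinane, NaHCO3, CH2Cl2, 0 °C
Reagents that add atoms: none
Why: Neutral Dess–Martin oxidation should give the β,γ-unsaturated aldehyde without epimerising C9 or moving the double bond into conjugation.

Step 15
Reactants: 22 aldehyde; 23 3,3-diethoxyprop-1-yne
Product: 25 7β-[(tert-butyldimethylsilyl)oxy]-16,16-diethoxy-14,15-dinorlabd-8(17)-en-12-yn-11-ol (both C11 epimers), via lithium acetylide 24 (not isolated)
Conditions: 23, n-BuLi, THF, −78 °C; then 22, −78 °C; aqueous NH4Cl
Reagents that add atoms: none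
Why: Fast 1,2-addition of the acetylide at −78 °C joins C11 to C12 without enolising the aldehyde; the C11 ratio is irrelevant because the centre is reset in steps 16 and 17.

Step 16
Reactants: 25 propargylic alcohols
Product: 26 7β-[(tert-butyldimethylsilyl)oxy]-16,16-diethoxy-14,15-dinorlabd-8(17)-en-12-yn-11-one
Conditions: Dess–Martin periodinane, NaHCO3, CH2Cl2, 0 °C
Reagents that add atoms: none
Why: Dess–Martin oxidation converges both epimers on one ynone under conditions that leave the acetal, silyl ether and the C9 centre intact.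

Step 17
Reactants: 26 ynone
Product: 27 (11S)-7β-[(tert-butyldimethylsilyl)oxy]-16,16-diethoxy-14,15-dinorlabd-8(17)-en-12-yn-11-ol
Conditions: (S)-2-methyl-CBS-oxazaborolidine [(S)-3,3-diphenyl-1-methyltetrahydro-1H,3H-pyrrolo[1,2-c][1,3,2]oxazaborole] (0.5 equiv), catecholborane, toluene, −78 °C
Reagents that add atoms: none
Why: Corey–Bakshi–Shibata reduction treats the alkynyl group as the small substituent and should give the (11S)-alcohol, the same sense as Felkin–Anh-type hydride delivery anti to C10 (matched case); catecholborane is chosen because it does not hydroborate the exocyclic alkene.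

Step 18
Reactants: 27 propargylic alcohol
Product: 29 (11S,12Z)-7β-[(tert-butyldimethylsilyl)oxy]-16,16-diethoxy-13-iodo-14,15-dinorlabda-8(17),12-dien-11-ol, via cyclic alkenylalanate 28 (not isolated)
Conditions: NaAlH2(OCH2CH2OMe)2 (Red-Al), THF, 0 °C → rt; EtOAc; then I2, THF, −78 °C
Reagents that add atoms: iodine, II
Why: Hydroxyl-directed trans-hydroalumination places hydrogen on C12 and aluminium on C13, and iodinolysis with retention should give the (Z)-iodoalkene in which C11 and the iodine are cis, the geometry the dioxepine ring needs.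

Step 19
Reactants: 29 alkenyl iodide; 30 (1,3-dioxolan-2-ylmethyl)zinc bromide
Product: 31 (11R,12E)-7β-[(tert-butyldimethylsilyl)oxy]-16,16-diethoxy-15,15-(ethylenedioxy)labda-8(17),12-dien-11-ol
Conditions: PdCl2(dppf) (5 mol %), 30 (3 equiv), THF, rt → 50 °C
Reagents that add atoms: none
Why: Negishi coupling with retention of alkene geometry installs C14–C15 as a masked acetaldehyde unit cis to C11; the C11 descriptor changes only through CIP priorities.

Step 20
Reactants: 31 allylic alcohol
Product: 33 (11S,12E)-7β-[(tert-butyldimethylsilyl)oxy]-16,16-diethoxy-15,15-(ethylenedioxy)labda-8(17),12-dien-11-yl hydroperoxide, via allylic mesylate 32 (not isolated)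
Conditions: Ms2O, Et3N, CH2Cl2, −40 °C; then H2O2 (50 % aq., excess), KOH, MeOH/THF, −20 → 0 °C
Reagents that add atoms: hydrogen peroxide, OO
Why: Perhydrolysis of a secondary sulfonate by the α-effect hydroperoxide anion is an SN2 displacement with inversion, here accelerated by the allylic position, and should convert the (11R)-mesylate into the (11S)-hydroperoxide; the SN2′ terminus C13 is fully substituted.

Step 21
Reactants: 33 protected hydroperoxide
Product: 35 (5S,7S,9R,10S,11S,12E,15R)-11,15-epidioxy-7,15-dihydroxylabda-8(17),12-dien-16-al (CNP0269954.2), via open hydroperoxy dialdehyde 34 (not isolated)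
Conditions: HCl (1 M aq.)/THF 1:2, 0 °C → rt
Reagents that add atoms: water, O
Why: Acid hydrolysis removes both acetals and the silyl ether, and the C11 hydroperoxide should then add to the C15 aldehyde (held cis across the C12=C13 bond) to close the seven-membered peroxy-hemiacetal under thermodynamic control, while the trans-disposed C16 aldehyde cannot cyclise.

**Compound list**

1 | 2,2-dimethylpent-4-enal | C=CCC(C)(C)C=O | starting material
2 | diethyl {2-[methoxy(methyl)amino]-2-oxoethyl}phosphonate | CCOP(=O)(CC(=O)N(C)OC)OCC | starting material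
3 | (2E)-N-methoxy-N,4,4-trimethylhepta-2,6-dienamide | C=CCC(C)(C)/C=C/C(=O)N(C)OC | intermediate
4 | but-2-yn-1-ol | CC#CCO | starting material
5 | (2-bromoprop-2-en-1-yl)trimethylsilane | C=C(Br)C[Si](C)(C)C | starting material
6 | [3-(trimethylsilyl)prop-1-en-2-yl]magnesium bromide | C=C([Mg]Br)C[Si](C)(C)C | intermediate
7 | 3-methyl-4-[3-(trimethylsilyl)prop-1-en-2-yl]-2,5-dihydro-1,2-oxamagnesole (chelated alkenylmagnesium alkoxide) | C=C(C[Si](C)(C)C)C1=C(C)[Mg]OC1 | intermediate
8 | (2Z)-3-iodo-2-[3-(trimethylsilyl)prop-1-en-2-yl]but-2-en-1-ol | C=C(C[Si](C)(C)C)/C(CO)=C(\C)I | intermediate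
9 | 1-[({(2Z)-3-iodo-2-[3-(trimethylsilyl)prop-1-en-2-yl]but-2-en-1-yl}oxy)methyl]-4-methoxybenzene | C=C(C[Si](C)(C)C)/C(COCc1ccc(OC)cc1)=C(\C)I | intermediate
10 | (2E)-7-(9-borabicyclo[3.3.1]nonan-9-yl)-N-methoxy-N,4,4-trimethylhept-2-enamide | CON(C)C(=O)/C=C/C(C)(C)CCCB1C2CCCC1CCC2 | intermediate
11 | (2E,8Z)-N-methoxy-9-{[(4-methoxybenzyl)oxy]methyl}-N,4,4,8-tetramethyl-10-[(trimethylsilyl)methyl]undeca-2,8,10-trienamide | CON(C)C(=O)/C=C/C(C)(C)CCC/C(C)=C(/C(=C)C[Si](C)(C)C)COCc1ccc(OC)cc1 | intermediate
12 | (2E,8Z)-9-{[(4-methoxybenzyl)oxy]methyl}-4,4,8-trimethyl-10-[(trimethylsilyl)methyl]undeca-2,8,10-trienal | O=C/C=C/C(C)(C)CCC/C(C)=C(/C(=C)C[Si](C)(C)C)COCc1ccc(OC)cc1 | intermediate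
13 | iminium trifluoroacetate of 12 with (2S,5S)-5-benzyl-2-tert-butyl-3-methylimidazolidin-4-one | C[Si](C)(C)CC(=C)/C(COCc1ccc(OC)cc1)=C(C)/CCCC(C)(C)/C=C/C=[N+]2[C@@H](Cc3ccccc3)C(=O)N(C)[C@H]2C(C)(C)C.[O-]C(=O)C(F)(F)F | intermediate
14 | 6α-formyl-11-[(4-methoxybenzyl)oxy]-17-(trimethylsilyl)-12,13,14,15,16-pentanorlabd-8-ene (5α-H, 10β-methyl) | C[Si](C)(C)CC1=C(COCc2ccc(OC)cc2)[C@@]3(C)CCCC(C)(C)[C@@H]3[C@@H](C=O)C1 | intermediate
15 | 11-[(4-methoxybenzyl)oxy]-17-(trimethylsilyl)-12,13,14,15,16-pentanorlabd-8-ene | C[Si](C)(C)CC1=C(COCc2ccc(OC)cc2)[C@@]3(C)CCCC(C)(C)[C@@H]3CC1 | intermediate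
16 | 11-[(4-methoxybenzyl)oxy]-12,13,14,15,16-pentanorlabd-8(17)-ene (9α-H; albicanol 4-methoxybenzyl ether) | C=C1[C@H](COCc2ccc(OC)cc2)[C@@]3(C)CCCC(C)(C)[C@@H]3CC1 | intermediate
17 | 11-[(4-methoxybenzyl)oxy]-12,13,14,15,16-pentanorlabd-8(17)-en-7α-ol | C=C1[C@H](COCc2ccc(OC)cc2)[C@@]3(C)CCCC(C)(C)[C@@H]3C[C@H]1O | intermediate
18 | 11-[(4-methoxybenzyl)oxy]-12,13,14,15,16-pentanorlabd-8(17)-en-7-one | C=C1[C@H](COCc2ccc(OC)cc2)[C@@]3(C)CCCC(C)(C)[C@@H]3CC1=O | intermediate
19 | 11-[(4-methoxybenzyl)oxy]-12,13,14,15,16-pentanorlabd-8(17)-en-7β-ol | C=C1[C@H](COCc2ccc(OC)cc2)[C@@]3(C)CCCC(C)(C)[C@@H]3C[C@@H]1O | intermediate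
20 | 7β-[(tert-butyldimethylsilyl)oxy]-11-[(4-methoxybenzyl)oxy]-12,13,14,15,16-pentanorlabd-8(17)-ene | C=C1[C@H](COCc2ccc(OC)cc2)[C@@]3(C)CCCC(C)(C)[C@@H]3C[C@@H]1O[Si](C)(C)C(C)(C)C | intermediate
21 | 7β-[(tert-butyldimethylsilyl)oxy]-12,13,14,15,16-pentanorlabd-8(17)-en-11-ol | C=C1[C@H](CO)[C@@]2(C)CCCC(C)(C)[C@@H]2C[C@@H]1O[Si](C)(C)C(C)(C)C | intermediate
22 | 7β-[(tert-butyldimethylsilyl)oxy]-12,13,14,15,16-pentanorlabd-8(17)-en-11-al | C=C1[C@H](C=O)[C@@]2(C)CCCC(C)(C)[C@@H]2C[C@@H]1O[Si](C)(C)C(C)(C)C | intermediate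
23 | 3,3-diethoxyprop-1-yne | C#CC(OCC)OCC | starting material
24 | (3,3-diethoxyprop-1-yn-1-yl)lithium | [Li]C#CC(OCC)OCC | intermediate
25 | 7β-[(tert-butyldimethylsilyl)oxy]-16,16-diethoxy-14,15-dinorlabd-8(17)-en-12-yn-11-ol (C11 epimers, C11 undefined) | C=C1[C@H](C(O)C#CC(OCC)OCC)[C@@]2(C)CCCC(C)(C)[C@@H]2C[C@@H]1O[Si](C)(C)C(C)(C)C | intermediate
26 | 7β-[(tert-butyldimethylsilyl)oxy]-16,16-diethoxy-14,15-dinorlabd-8(17)-en-12-yn-11-one | C=C1[C@H](C(=O)C#CC(OCC)OCC)[C@@]2(C)CCCC(C)(C)[C@@H]2C[C@@H]1O[Si](C)(C)C(C)(C)C | intermediate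
27 | (11S)-7β-[(tert-butyldimethylsilyl)oxy]-16,16-diethoxy-14,15-dinorlabd-8(17)-en-12-yn-11-ol | C=C1[C@H]([C@H](O)C#CC(OCC)OCC)[C@@]2(C)CCCC(C)(C)[C@@H]2C[C@@H]1O[Si](C)(C)C(C)(C)C | intermediate
28 | sodium 2,2-bis(2-methoxyethoxy)-2,5-dihydro-1,2-oxaluminol-2-uide from 27 (Al on C13, O on C11) | [Na+].C=C1[C@H]([C@@H]3O[Al-](OCCOC)(OCCOC)C(C(OCC)OCC)=C3)[C@@]2(C)CCCC(C)(C)[C@@H]2C[C@@H]1O[Si](C)(C)C(C)(C)C | intermediate
29 | (11S,12Z)-7β-[(tert-butyldimethylsilyl)oxy]-16,16-diethoxy-13-iodo-14,15-dinorlabda-8(17),12-dien-11-ol | C=C1[C@H]([C@H](O)/C=C(\I)C(OCC)OCC)[C@@]2(C)CCCC(C)(C)[C@@H]2C[C@@H]1O[Si](C)(C)C(C)(C)C | intermediate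
30 | (1,3-dioxolan-2-ylmethyl)zinc bromide | Br[Zn]CC1OCCO1 | starting material
31 | (11R,12E)-7β-[(tert-butyldimethylsilyl)oxy]-16,16-diethoxy-15,15-(ethylenedioxy)labda-8(17),12-dien-11-ol | C=C1[C@H]([C@H](O)/C=C(\CC3OCCO3)C(OCC)OCC)[C@@]2(C)CCCC(C)(C)[C@@H]2C[C@@H]1O[Si](C)(C)C(C)(C)C | intermediate
32 | (11R,12E)-11-methanesulfonate of 31 | C=C1[C@H]([C@H](OS(C)(=O)=O)/C=C(\CC3OCCO3)C(OCC)OCC)[C@@]2(C)CCCC(C)(C)[C@@H]2C[C@@H]1O[Si](C)(C)C(C)(C)C | intermediate
33 | (11S,12E)-7β-[(tert-butyldimethylsilyl)oxy]-16,16-diethoxy-15,15-(ethylenedioxy)labda-8(17),12-dien-11-yl hydroperoxide | C=C1[C@H]([C@@H](OO)/C=C(\CC3OCCO3)C(OCC)OCC)[C@@]2(C)CCCC(C)(C)[C@@H]2C[C@@H]1O[Si](C)(C)C(C)(C)C | intermediate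
34 | (11S,12E)-11-hydroperoxy-7β-hydroxylabda-8(17),12-diene-15,16-dial | C=C1[C@H]([C@@H](OO)/C=C(\CC=O)C=O)[C@@]2(C)CCCC(C)(C)[C@@H]2C[C@@H]1O | intermediate
35 | (5S,7S,9R,10S,11S,12E,15R)-11,15-epidioxy-7,15-dihydroxylabda-8(17),12-dien-16-al | C=C1[C@H]([C@@H]2C=C(C=O)C[C@H](O)OO2)[C@@]2(C)CCCC(C)(C)[C@@H]2C[C@@H]1O | target

**Step count and risks**

Total step count: 21. Longest linear sequence: 20 steps (steps 2 to 21; step 1 is a one-step side branch that joins in step 4).

The three steps most likely to fail: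

1. Step 6. What may go wrong: the cycloaddition may be too slow, because the C5–C10 bond joins a neopentyl dienophile carbon to a fully substituted diene terminus. Acid-promoted protodesilylation of the 2-(silylmethyl)diene or an uncatalysed, racemic background reaction could then take over, and facial control could erode. The facial sense is assigned by analogy with the usual shielding model for this catalyst; if the opposite sense were found, the (2R,5R)-catalyst would be used.
   Fallback (auxiliary-controlled, Lewis acid-promoted cycloaddition, no Brønsted acid), setting out from 12 and returning at 14: Pinnick oxidation of 12 (NaClO2, NaH2PO4, 2-methylbut-2-ene, t-BuOH/H2O) should give (2E,8Z)-9-{[(4-methoxybenzyl)oxy]methyl}-4,4,8-trimethyl-10-[(trimethylsilyl)methyl]undeca-2,8,10-trienoic acid F1. Activation as the pivaloyl mixed anhydride and acylation of lithiated (4S)-4-benzyl-1,3-oxazolidin-2-one should give the N-trienoyl oxazolidinone F2. Me2AlCl (1.5 equiv, CH2Cl2, −30 °C) forms the chelated s-cis acyl oxazolidinone, in which the auxiliary benzyl group shields the Re face of C5, and the known endo-selective intramolecular Diels–Alder reaction of trienimides should give the trans-fused cycloadduct imide F3. LiBH4 (MeOH, THF, 0 °C) cleaves the auxiliary to give the 6α-hydroxymethyl compound F4, and Dess–Martin oxidation of F4 gives 14.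

2. Step 20. What may go wrong: slow substitution at the hindered C11 may lose out to E2 elimination toward a conjugated diene, and the new secondary hydroperoxide may fragment under base to the C11 ketone (Kornblum–DeLaMare).
   Fallback (mono-protected peroxide nucleophile, so that no free hydroperoxide is exposed to base), setting out from 31 and returning at 34: mesylate 32 is formed as before and treated with 2-methoxypropan-2-yl hydroperoxide (prepared by ozonolysis of 2,3-dimethylbut-2-ene in methanol) and CsOH·H2O in DMF at 0 °C. This known displacement of secondary sulfonates with inversion should give the (11S)-peroxyketal, 11-[(2-methoxypropan-2-yl)peroxy] derivative F5. The acid conditions of step 21 cleave the peroxyketal together with the acetals and the silyl ether, giving 34 and then 35.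

3. Step 18. What may go wrong: the alkenylalanate may lose ethoxide from the neighbouring acetal (β-elimination to an alkoxyallene), or iodinolysis may be incomplete.
   Fallback (transition-metal-catalysed trans-hydrosilylation in place of hydroalumination), setting out from 27 and returning at 29: [Cp*Ru(MeCN)3]PF6 (2 mol %) and benzyldimethylsilane in CH2Cl2 at 0 °C should add H and Si trans across the alkyne, with silicon on the carbon remote from the hydroxyl, to give the (11S,12Z)-13-[benzyl(dimethyl)silyl] alkenylsilane F6. Iododesilylation of F6 with N-iodosuccinimide in hexafluoropropan-2-ol at 0 °C, with retention, gives 29.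

Further compounds
F1 | step 6 | (2E,8Z)-9-{[(4-methoxybenzyl)oxy]methyl}-4,4,8-trimethyl-10-[(trimethylsilyl)methyl]undeca-2,8,10-trienoic acid | OC(=O)/C=C/C(C)(C)CCC/C(C)=C(/C(=C)C[Si](C)(C)C)COCc1ccc(OC)cc1
F2 | step 6 | (4S)-4-benzyl-3-[(2E,8Z)-9-{[(4-methoxybenzyl)oxy]methyl}-4,4,8-trimethyl-10-[(trimethylsilyl)methyl]undeca-2,8,10-trienoyl]-1,3-oxazolidin-2-one | O=C(/C=C/C(C)(C)CCC/C(C)=C(/C(=C)C[Si](C)(C)C)COCc1ccc(OC)cc1)N1[C@@H](Cc2ccccc2)COC1=O
F3 | step 6 | (4S)-4-benzyl-3-{[11-[(4-methoxybenzyl)oxy]-17-(trimethylsilyl)-12,13,14,15,16-pentanorlabd-8-en-6α-yl]carbonyl}-1,3-oxazolidin-2-one | C[Si](C)(C)CC1=C(COCc2ccc(OC)cc2)[C@@]3(C)CCCC(C)(C)[C@@H]3[C@@H](C(=O)N4[C@@H](Cc5ccccc5)COC4=O)C1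
F4 | step 6 | 6α-(hydroxymethyl)-11-[(4-methoxybenzyl)oxy]-17-(trimethylsilyl)-12,13,14,15,16-pentanorlabd-8-ene | C[Si](C)(C)CC1=C(COCc2ccc(OC)cc2)[C@@]3(C)CCCC(C)(C)[C@@H]3[C@@H](CO)C1
F5 | step 20 | (11S,12E)-7β-[(tert-butyldimethylsilyl)oxy]-16,16-diethoxy-15,15-(ethylenedioxy)-11-[(2-methoxypropan-2-yl)peroxy]labda-8(17),12-diene | C=C1[C@H]([C@@H](OOC(C)(C)OC)/C=C(\CC3OCCO3)C(OCC)OCC)[C@@]2(C)CCCC(C)(C)[C@@H]2C[C@@H]1O[Si](C)(C)C(C)(C)C
F6 | step 18 | (11S,12Z)-13-[benzyl(dimethyl)silyl]-7β-[(tert-butyldimethylsilyl)oxy]-16,16-diethoxy-14,15-dinorlabda-8(17),12-dien-11-ol | C=C1[C@H]([C@H](O)/C=C(\[Si](C)(C)Cc3ccccc3)C(OCC)OCC)[C@@]2(C)CCCC(C)(C)[C@@H]2C[C@@H]1O[Si](C)(C)C(C)(C)C
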